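**Retrosynthetic overview** (locants follow 9,10-seco-kaurane numbering: ring A = C1–C5/C10, lactone C19(=O)–O–C6, C7 methylene, bicyclo[3.2.1]octenone = C8, C9, C11–C16, C17 = exocyclic CH2)
1. Target 25 ⇐ 23: the C11=C12 enone is unveiled last from a C9 silyl enol ether (Saegusa–Ito); the endo C15 acetate comes from exo-face hydride reduction of a 15-ketone while that enol ether masks C9.
2. Key disconnection (one operation, three C–C bonds): C6–C7, C8–C14 (ring C, the cyclohexanone) and C13–C16 (ring D, the methylenecyclopentane), by a radical relay between lactone selenide 9 (ring A plus γ-lactone) and the acyclic α-methylene ketone 17.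
3. Enabling feature: the quaternary bridgehead C8 lies α to the C9 ketone and carries the C7 methylene, so its latent form is the enone C7=C8–C9=O. A radical at the lactone carbinol carbon C6 adding to C7 creates the C8 α-keto radical between a C11–C14 pentenyl arm and a C15–C16≡C17 propargyl arm, which close the bicyclo[3.2.1]octane. The C15 silyloxy stereocentre steers the face of C8 and is afterwards inverted through the ketone.
4. 9 comes from an enone ester by asymmetric conjugate methylation/glyoxylate aldol/lactonisation, hydration at C10 and decarboxylative selenation (the glyoxylate ester carbon is a traceless radical handle); 17 comes from a Morita–Baylis–Hillman reaction plus lipase resolution.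
5. Ring order: ring A is bought, the γ-lactone closes in step 1, rings C and D close together in step 11.

Key step: step 11

Remark: the C6 centre of 3–9 (the carbon that becomes the C6 radical) is deliberately left uncontrolled and is written without configuration.

Step 1
Reactants: 1 methyl 3-oxocyclohex-1-ene-1-carboxylate; 2 ethyl glyoxylate
Product: 4 ethyl (3aR,7aS)-3a-methyl-3,7-dioxooctahydro-2-benzofuran-1-carboxylate (C1 epimers), via aldol adduct 3 (not isolated)
Conditions: Me2Zn, Cu(OTf)2 (5 mol %), chiral sulfonate-bearing imidazolinium salt (carbene ligand precursor, 6 mol %), t-BuOMe, −30 °C; then 2, −78 → 23 °C; aq NH4Cl; PPTS, PhMe, 60 °C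
Reagents that add atoms: dimethylzinc, C[Zn]C
Why: Copper-catalysed asymmetric conjugate addition of Me2Zn to the β-carboalkoxy enone sets the quaternary C4 (R) under control of the chiral carbene ligand, the zinc enolate is trapped at C5 by the glyoxylate (aldol), and only the C5 epimer with the carbinol cis to the C4 ester can lactonise, so the epimerisable C5 (α to the C10 ketone) is funnelled into the cis-fused lactone.

Step 2
Reactants: 4 keto lactone ester
Product: 5 ethyl (3aR,7aS)-3a-methyl-7-methylidene-3-oxooctahydro-2-benzofuran-1-carboxylate (C1 epimers)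
Conditions: Zn, CH2Br2, TiCl4 (preformed Lombardo reagent), THF/CH2Cl2, 0 → 23 °C
Reagents that add atoms: dibromomethane, BrCBr
Why: Takai–Lombardo methylenation converts the hindered C10 ketone into the exocyclic alkene under non-basic conditions, so the β-acyloxy ketone neither eliminates nor epimerises at C5; no stereocentre is formed.

Step 3
Reactants: 5 methylidene lactone ester
Product: 6 ethyl (3aR,7R,7aS)-7-hydroxy-3a,7-dimethyl-3-oxooctahydro-2-benzofuran-1-carboxylate (C1 epimers)
Conditions: Mn(dpm)3 (10 mol %), PhSiH3, O2 (1 atm), i-PrOH/CH2Cl2, 0 → 23 °C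
Reagents that add atoms: dioxygen, O=O
Why: Mukaiyama hydration (hydrogen-atom transfer to the 1,1-disubstituted alkene, then capture of the tertiary C10 radical by O2) gives the Markovnikov alcohol, and O2 should enter on the convex face of the cis-fused bicycle, anti to the lactone ring on C4 and C5, placing the hydroxyl cis to H5 and to the C4 methyl (10R).

Step 4
Reactants: 6 hydroxy lactone ester
Product: 7 (3aR,7R,7aS)-7-hydroxy-3a,7-dimethyl-3-oxooctahydro-2-benzofuran-1-carboxylic acid (C1 epimers)
Conditions: LiOH·H2O, THF/H2O, 0 → 23 °C; then 1 M HCl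
Reagents that add atoms: lithium hydroxide, [Li+].[OH-]
Why: Saponification of the ethyl ester; the lactone also opens but recloses on acidification because only the C6 hydroxyl is cis to the C19 carboxyl (the C10 hydroxyl is trans and cannot lactonise), and no retained stereocentre is touched.

Step 5
Reactants: 7 lactone acid
Product: 9 (3aR,4R,7aR)-4-hydroxy-4,7a-dimethyl-3-(phenylselanyl)hexahydro-2-benzofuran-1(3H)-one (C3 epimers), via Barton ester 8 (not isolated)
Conditions: 1-hydroxypyridine-2(1H)-thione, DCC, DMAP (cat.), CH2Cl2, dark, 0 → 23 °C; then (PhSe)2, hν (tungsten lamp), 10 °C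
Reagents that add atoms: diphenyl diselenide, c1ccc(cc1)[Se][Se]c1ccccc1; 1-hydroxypyridine-2(1H)-thione, ON1C=CC=CC1=S (ends only in intermediate 8)
Why: Barton decarboxylation: photolysis of the thiohydroxamate ester releases CO2 and the α-acyloxy C6 radical, which diphenyl diselenide traps, so the glyoxylate carboxyl carbon serves as a traceless handle for the radical precursor; the C6–Se centre need not be controlled.

Step 6
Reactants: 10 pent-4-enoyl chloride; 11 tributyl(vinyl)stannane
Product: 12 hepta-1,6-dien-3-one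
Conditions: PdCl2(PPh3)2 (2 mol %), THF, 50 °C
Reagents that add atoms: none
Why: Stille coupling of an acid chloride with a vinylstannane gives the vinyl ketone directly; no stereocentre.

Step 7
Reactants: 12 hepta-1,6-dien-3-one; 13 3-(trimethylsilyl)prop-2-ynal
Product: 14 rac-7-hydroxy-6-methylidene-9-(trimethylsilyl)non-1-en-8-yn-5-one
Conditions: DABCO (20 mol %), THF, 0 → 23 °C
Reagents that add atoms: none
Why: Morita–Baylis–Hillman reaction: DABCO adds to the vinyl ketone and the resulting enolate attacks the electrophilic ynal, giving the α-methylene β-hydroxy ketone that holds C7–C9 and C11–C17; the carbinol (C15) forms racemic, and the silyl group keeps the amine from adding to the alkyne terminus.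

Step 8
Reactants: 14 silylated Baylis–Hillman adduct
Product: 15 rac-7-hydroxy-6-methylidenenon-1-en-8-yn-5-one
Conditions: TBAF, AcOH, THF, 0 °C
Reagents that add atoms: none
Why: Fluoride protodesilylation of the alkynylsilane, buffered with acetic acid so that the base-sensitive Baylis–Hillman adduct survives.

Step 9
Reactants: 15 racemic alcohol
Product: 16 (7S)-7-hydroxy-6-methylidenenon-1-en-8-yn-5-one
Conditions: Novozym 435 (immobilised Candida antarctica lipase B), vinyl acetate, t-BuOMe, 30 °C, stopped just past half conversion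
Reagents that add atoms: none
Why: Lipase-catalysed kinetic resolution by transesterification: by the Kazlauskas rule the (7R) alcohol (ethynyl as medium, acylvinyl as large substituent) is acetylated and the (7S) alcohol is recovered.

Step 10
Reactants: 16 (7S) alcohol
Product: 17 (7S)-6-methylidene-7-[(triethylsilyl)oxy]non-1-en-8-yn-5-one
Conditions: TESCl, imidazole, CH2Cl2, 0 °C
Reagents that add atoms: chlorotriethylsilane, CC[Si](Cl)(CC)CC
Why: Silylation of the secondary alcohol; the bulky triethylsilyloxy group is the steric control element for step 11 and the stereocentre is untouched.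

Step 11
Reactants: 9 lactone selenide; 17 silyloxy enynone
Product: 19 (3R,3aS,4R,7aR)-4-hydroxy-3-{[(1R,5R,7S)-7-hydroxy-6-methylidene-2-oxobicyclo[3.2.1]octan-1-yl]methyl}-4,7a-dimethylhexahydro-2-benzofuran-1(3H)-one, via triethylsilyl ether 18 (not isolated)
Conditions: 17 (1.5 equiv), PhH (0.2 M in 17), 80 °C; Bu3SnH and AIBN added by syringe pump over 10 h; then PPTS, MeOH, 23 °C
Reagents that add atoms: none
Why: Bu3Sn• abstracts PhSe from 9, the α-acyloxy C6 radical adds to the unsubstituted alkene terminus C7 of 17 (Giese addition), the tertiary α-keto radical at C8 closes ring C onto the terminal alkene (new C8–C14 bond), the secondary C13 radical closes ring D onto the alkyne (new C13–C16 bond) and the vinyl radical at C17 takes hydrogen from Bu3SnH; methanolysis then frees the C15 hydroxyl. The closest known reaction types are tin hydride-mediated radical conjugate addition–cyclisation cascades and the tandem cyclisation of α-propargyl 2-oxohex-5-enyl radicals to 6-methylidenebicyclo[3.2.1]octan-2-ones. Ring C closes 6-endo-trig, favoured over 5-exo because the carbonyl lies inside the forming ring and the radical carbon is fully substituted, and ring D closes 5-exo-dig from the chair cyclohexanone with the propargylic arm axial. C6 is set by approach of 17 to the convex face of the cis-fused lactone radical, trans to C10 on C5; C8 is set by 1,2-induction from C15, whose hydrogen eclipses the C8–C9 bond to avoid allylic strain while the alkene chain attacks anti to the triethylsilyloxy group; C13 follows from C8 because the two-carbon bridge can only span the ring 1,3-diaxially. The (7S) configuration of 17 is chosen so that this induction gives the (8R,13R) core with the C15 oxygen exo, an orientation corrected in steps 12 to 14. The step needs addition to C7 to outrun reduction of the C6 radical (secured by the electron-poor 1,1-disubstituted enone used in excess) and ring closure at C8 to outrun hydrogen transfer (secured by keeping Bu3SnH low through slow addition).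

Step 12
Reactants: 19 cascade diol
Product: 20 (3R,3aS,4R,7aR)-4-hydroxy-4,7a-dimethyl-3-{[(1S,5R)-6-methylidene-2,7-dioxobicyclo[3.2.1]octan-1-yl]methyl}hexahydro-2-benzofuran-1(3H)-one
Conditions: Dess–Martin periodinane, NaHCO3, CH2Cl2, 0 → 23 °C
Reagents that add atoms: none
Why: Dess–Martin oxidation of the allylic C15 alcohol to the α-methylene ketone erases the control stereocentre; C8 is quaternary, so the 1,3-diketone cannot enolise or epimerise there, and the tertiary hydroxyl is inert.

Step 13
Reactants: 20 enedione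
Product: 21 (3R,3aS,4R,7aR)-4-[(tert-butyldimethylsilyl)oxy]-3-{[(1S,5R)-2-[(tert-butyldimethylsilyl)oxy]-6-methylidene-7-oxobicyclo[3.2.1]oct-2-en-1-yl]methyl}-4,7a-dimethylhexahydro-2-benzofuran-1(3H)-one
Conditions: TBSOTf (3 equiv), Et3N, CH2Cl2, −78 → 0 °C
Reagents that add atoms: tert-butyldimethylsilyl trifluoromethanesulfonate, CC(C)(C)[Si](C)(C)OS(=O)(=O)C(F)(F)F
Why: Enol silylation with a silyl triflate and amine base: the C15 ketone has no α-hydrogen and C8 is quaternary, so only C11 can be deprotonated and the C9 enol ether forms regiospecifically, masking C9 for step 14 and preparing step 16; the tertiary C10 hydroxyl is silylated as well.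

Step 14
Reactants: 21 bis-silyl ketone
Product: 22 (3R,3aS,4R,7aR)-4-[(tert-butyldimethylsilyl)oxy]-3-{[(1R,5R,7R)-2-[(tert-butyldimethylsilyl)oxy]-7-hydroxy-6-methylidenebicyclo[3.2.1]oct-2-en-1-yl]methyl}-4,7a-dimethylhexahydro-2-benzofuran-1(3H)-one
Conditions: NaBH4, CeCl3·7H2O, MeOH/THF, −78 °C
Reagents that add atoms: none
Why: Luche reduction: 1,2-hydride addition to the C15 ketone from the exo face (syn to the one-carbon bridge C14), because the endo face is screened by the C9–C11–C12 bridge and its silyloxy group, gives the endo (15R) allylic alcohol; the enol ether and the lactone are not reduced.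

Step 15
Reactants: 22 endo allylic alcohol
Product: 23 (1R,5R,7R)-2-[(tert-butyldimethylsilyl)oxy]-1-{[(3R,3aS,4R,7aR)-4-[(tert-butyldimethylsilyl)oxy]-4,7a-dimethyl-1-oxooctahydro-2-benzofuran-3-yl]methyl}-6-methylidenebicyclo[3.2.1]oct-2-en-7-yl acetate
Conditions: Ac2O, DMAP, Et3N, CH2Cl2, 23 °C
Reagents that add atoms: acetic anhydride, CC(=O)OC(C)=O
Why: DMAP-catalysed acetylation of the secondary allylic alcohol with retention at C15; the tertiary hydroxyl is protected and the enol ether is stable to these conditions.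

Step 16
Reactants: 23 enol ether acetate
Product: 24 (1R,5S,7R)-1-{[(3R,3aS,4R,7aR)-4-[(tert-butyldimethylsilyl)oxy]-4,7a-dimethyl-1-oxooctahydro-2-benzofuran-3-yl]methyl}-6-methylidene-2-oxobicyclo[3.2.1]oct-3-en-7-yl acetate
Conditions: Pd(OAc)2 (1.2 equiv), MeCN, 23 °C
Reagents that add atoms: none
Why: Saegusa–Ito oxidation: palladation of the silyl enol ether at C11 and β-hydride elimination from C12 install the C11=C12 enone regiospecifically; stoichiometric palladium acetate avoids turnover of palladium metal that could ionise the allylic acetate.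

Step 17
Reactants: 24 silyl-protected enone
Product: 25 (1R,5S,7R)-1-{[(3R,3aS,4R,7aR)-4-hydroxy-4,7a-dimethyl-1-oxooctahydro-2-benzofuran-3-yl]methyl}-6-methylidene-2-oxobicyclo[3.2.1]oct-3-en-7-yl acetate
Conditions: HF·pyridine, pyridine/THF, 0 → 23 °C
Reagents that add atoms: none
Why: Fluoride-mediated cleavage of the tertiary silyl ether; the acetate, enone and lactone are stable to buffered HF and no stereocentre is touched.

**Compound list**
1 | methyl 3-oxocyclohex-1-ene-1-carboxylate | COC(=O)C1=CC(=O)CCC1 | starting material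
2 | ethyl glyoxylate | CCOC(=O)C=O | starting material
3 | methyl (1R)-2-(2-ethoxy-1-hydroxy-2-oxoethyl)-1-methyl-3-oxocyclohexane-1-carboxylate (C2 and carbinol epimers) | COC(=O)[C@]1(C)CCCC(=O)C1C(O)C(=O)OCC | intermediate
4 | ethyl (3aR,7aS)-3a-methyl-3,7-dioxooctahydro-2-benzofuran-1-carboxylate (C1 epimers) | CCOC(=O)C1OC(=O)[C@]2(C)CCCC(=O)[C@H]12 | intermediate
5 | ethyl (3aR,7aS)-3a-methyl-7-methylidene-3-oxooctahydro-2-benzofuran-1-carboxylate (C1 epimers) | CCOC(=O)C1OC(=O)[C@]2(C)CCCC(=C)[C@H]12 | intermediate
6 | ethyl (3aR,7R,7aS)-7-hydroxy-3a,7-dimethyl-3-oxooctahydro-2-benzofuran-1-carboxylate (C1 epimers) | CCOC(=O)C1OC(=O)[C@]2(C)CCC[C@@](C)(O)[C@H]12 | intermediate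
7 | (3aR,7R,7aS)-7-hydroxy-3a,7-dimethyl-3-oxooctahydro-2-benzofuran-1-carboxylic acid (C1 epimers) | OC(=O)C1OC(=O)[C@]2(C)CCC[C@@](C)(O)[C@H]12 | intermediate
8 | 2-thioxopyridin-1(2H)-yl (3aR,7R,7aS)-7-hydroxy-3a,7-dimethyl-3-oxooctahydro-2-benzofuran-1-carboxylate (C1 epimers) | O=C(ON1C=CC=CC1=S)C1OC(=O)[C@]2(C)CCC[C@@](C)(O)[C@H]12 | intermediate
9 | (3aR,4R,7aR)-4-hydroxy-4,7a-dimethyl-3-(phenylselanyl)hexahydro-2-benzofuran-1(3H)-one (C3 epimers) | c1ccccc1[Se]C1OC(=O)[C@]2(C)CCC[C@@](C)(O)[C@H]12 | intermediate
10 | pent-4-enoyl chloride | C=CCCC(Cl)=O | starting material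
11 | tributyl(vinyl)stannane | C=C[Sn](CCCC)(CCCC)CCCC | starting material
12 | hepta-1,6-dien-3-one | C=CCCC(=O)C=C | intermediate
13 | 3-(trimethylsilyl)prop-2-ynal | C[Si](C)(C)C#CC=O | starting material
14 | rac-7-hydroxy-6-methylidene-9-(trimethylsilyl)non-1-en-8-yn-5-one | C=CCCC(=O)C(=C)C(O)C#C[Si](C)(C)C | intermediate
15 | rac-7-hydroxy-6-methylidenenon-1-en-8-yn-5-one | C=CCCC(=O)C(=C)C(O)C#C | intermediate
16 | (7S)-7-hydroxy-6-methylidenenon-1-en-8-yn-5-one | C=CCCC(=O)C(=C)[C@@H](O)C#C | intermediate
17 | (7S)-6-methylidene-7-[(triethylsilyl)oxy]non-1-en-8-yn-5-one | C=CCCC(=O)C(=C)[C@@H](O[Si](CC)(CC)CC)C#C | intermediate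
18 | (3R,3aS,4R,7aR)-4-hydroxy-4,7a-dimethyl-3-{[(1R,5R,7S)-6-methylidene-2-oxo-7-[(triethylsilyl)oxy]bicyclo[3.2.1]octan-1-yl]methyl}hexahydro-2-benzofuran-1(3H)-one | C=C1[C@@H]2CCC(=O)[C@@](C[C@H]3OC(=O)[C@]4(C)CCC[C@@](C)(O)[C@H]34)(C2)[C@H]1O[Si](CC)(CC)CC | intermediate
19 | (3R,3aS,4R,7aR)-4-hydroxy-3-{[(1R,5R,7S)-7-hydroxy-6-methylidene-2-oxobicyclo[3.2.1]octan-1-yl]methyl}-4,7a-dimethylhexahydro-2-benzofuran-1(3H)-one | C=C1[C@@H]2CCC(=O)[C@@](C[C@H]3OC(=O)[C@]4(C)CCC[C@@](C)(O)[C@H]34)(C2)[C@H]1O | intermediate
20 | (3R,3aS,4R,7aR)-4-hydroxy-4,7a-dimethyl-3-{[(1S,5R)-6-methylidene-2,7-dioxobicyclo[3.2.1]octan-1-yl]methyl}hexahydro-2-benzofuran-1(3H)-one | C=C1[C@@H]2CCC(=O)[C@@](C[C@H]3OC(=O)[C@]4(C)CCC[C@@](C)(O)[C@H]34)(C2)C1=O | intermediate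
21 | (3R,3aS,4R,7aR)-4-[(tert-butyldimethylsilyl)oxy]-3-{[(1S,5R)-2-[(tert-butyldimethylsilyl)oxy]-6-methylidene-7-oxobicyclo[3.2.1]oct-2-en-1-yl]methyl}-4,7a-dimethylhexahydro-2-benzofuran-1(3H)-one | C=C1[C@@H]2CC=C(O[Si](C)(C)C(C)(C)C)[C@@](C[C@H]3OC(=O)[C@]4(C)CCC[C@@](C)(O[Si](C)(C)C(C)(C)C)[C@H]34)(C2)C1=O | intermediate
22 | (3R,3aS,4R,7aR)-4-[(tert-butyldimethylsilyl)oxy]-3-{[(1R,5R,7R)-2-[(tert-butyldimethylsilyl)oxy]-7-hydroxy-6-methylidenebicyclo[3.2.1]oct-2-en-1-yl]methyl}-4,7a-dimethylhexahydro-2-benzofuran-1(3H)-one | C=C1[C@@H]2CC=C(O[Si](C)(C)C(C)(C)C)[C@@](C[C@H]3OC(=O)[C@]4(C)CCC[C@@](C)(O[Si](C)(C)C(C)(C)C)[C@H]34)(C2)[C@@H]1O | intermediate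
23 | (1R,5R,7R)-2-[(tert-butyldimethylsilyl)oxy]-1-{[(3R,3aS,4R,7aR)-4-[(tert-butyldimethylsilyl)oxy]-4,7a-dimethyl-1-oxooctahydro-2-benzofuran-3-yl]methyl}-6-methylidenebicyclo[3.2.1]oct-2-en-7-yl acetate | C=C1[C@@H]2CC=C(O[Si](C)(C)C(C)(C)C)[C@@](C[C@H]3OC(=O)[C@]4(C)CCC[C@@](C)(O[Si](C)(C)C(C)(C)C)[C@H]34)(C2)[C@@H]1OC(C)=O | intermediate
24 | (1R,5S,7R)-1-{[(3R,3aS,4R,7aR)-4-[(tert-butyldimethylsilyl)oxy]-4,7a-dimethyl-1-oxooctahydro-2-benzofuran-3-yl]methyl}-6-methylidene-2-oxobicyclo[3.2.1]oct-3-en-7-yl acetate | C=C1[C@@H]2C=CC(=O)[C@@](C[C@H]3OC(=O)[C@]4(C)CCC[C@@](C)(O[Si](C)(C)C(C)(C)C)[C@H]34)(C2)[C@@H]1OC(C)=O | intermediate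
25 | (1R,5S,7R)-1-{[(3R,3aS,4R,7aR)-4-hydroxy-4,7a-dimethyl-1-oxooctahydro-2-benzofuran-3-yl]methyl}-6-methylidene-2-oxobicyclo[3.2.1]oct-3-en-7-yl acetate | C=C1[C@@H]2C=CC(=O)[C@@](C[C@H]3OC(=O)[C@]4(C)CCC[C@@](C)(O)[C@H]34)(C2)[C@@H]1OC(C)=O | target

**Summary**
Total step count: 17. Longest linear sequence: 12 steps (steps 1–5, then 11–17; the branch 6–10, then 11–17, is equally long).

Steps most likely to fail:

Step 11. Hydrogen transfer from the tin hydride to the C8 radical before ring C closes would stop the relay at the open-chain conjugate adduct, and face selection at C8 may be weak. The fallback separates the addition from the ring closures. It sets out from 9 and 17: irradiation with (Bu3Sn)2 (10 mol %) in benzene, without any hydride source, should give by phenylselenium group transfer the phenylselenium-transfer adduct F1, a tertiary α-(phenylselanyl) ketone. F1 is then treated at high dilution with Bu3SnH (slow addition, Et3B/air, 23 °C), which regenerates the C8 radical with no bimolecular step left to compete; the same 6-endo/5-exo-dig closure gives 18, and methanolysis brings the route back at 19.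

Step 1. β-Elimination or retro-aldol loss of the zinc aldolate, or incomplete equilibration at C5, would keep the lactone from forming in one pot. The fallback sets out from 1: the conjugate addition is run alone and the zinc enolate is silylated (TMSCl) to the trimethylsilyl enol ether F2. A Mukaiyama aldol reaction of F2 with 2 (TiCl4, CH2Cl2, −78 °C) gives 3 as an isolated compound, and camphorsulfonic acid in toluene closes the lactone with equilibration at C5, coming back to the route at 4.

Step 3. Capture of the C10 radical by O2 from the concave face would give the C10 epimer, recognisable because its hydroxyl is cis to C19 and translactonises.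

Further compounds
F1 | step 11 | (3R,3aS,4R,7aR)-4-hydroxy-4,7a-dimethyl-3-{(3S)-2-(pent-4-enoyl)-2-(phenylselanyl)-3-[(triethylsilyl)oxy]pent-4-yn-1-yl}hexahydro-2-benzofuran-1(3H)-one (C2' epimers) | C=CCCC(=O)C([Se]c1ccccc1)(C[C@H]1OC(=O)[C@]2(C)CCC[C@@](C)(O)[C@H]12)[C@@H](O[Si](CC)(CC)CC)C#C
F2 | step 1 | methyl (1R)-1-methyl-3-[(trimethylsilyl)oxy]cyclohex-2-ene-1-carboxylate | COC(=O)[C@]1(C)CCCC(O[Si](C)(C)C)=C1
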